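**Plan**
- Retrosynthesis: the benzyl ether on the 3'-oxygen is removed first. Ring C is then cut at C4–C4a and O1–C2, which leaves a phloroglucinol with one free ring carbon and an aroylacetate carrying ring B. Ring A is cut last, at C5–C6 and C8–C8a.
- Enabling feature (flavone numbering): ring A has a mirror line through C7 and C4a and carries OH/OMe/OH/OMe/OH in alternation. C6–C7–C8 is therefore 1,3-dimethoxyacetone (carbonyl carbon = C7, methoxymethylene carbons = C6 and C8), and C5–C4a–C8a is a malonyl unit (carbonyls = C5 and C8a, CH2 = C4a).
- Forward: ring A is made first from these two open-chain three-carbon pieces. Ring C is then fused on by thermal condensation with the β-keto ester of ring B (from 3-hydroxy-4-methoxyacetophenone), and hydrogenolysis of the benzyl ether ends the route.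
- Stereochemistry: the target has no stereocentre. The symmetry of the ring A triol makes the two hydroxyls beside its only C–H equivalent, so the annulation has a single possible outcome.

Key step: step 2

Remark: acerosin is taken as 5,7,3'-trihydroxy-6,8,4'-trimethoxyflavone (achiral); ring atoms are named in flavone numbering throughout.

**Route**

Step 1
Reactants: 1 1,3-dimethoxypropan-2-ol
Product: 2 1,3-dimethoxypropan-2-one
Conditions: 2-iodoxybenzoic acid (1.5 equiv), EtOAc, 80 °C; filter, distil
Reagents that add atoms: none
Why: Hypervalent-iodine oxidation of a secondary alcohol to the ketone; the ether groups are inert, and the non-aqueous work-up (filtration of the spent oxidant, distillation) suits a volatile, water-miscible product.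

Step 2
Reactants: 2 1,3-dimethoxypropan-2-one (3 equiv); 3 bis(2,4,6-trichlorophenyl) malonate
Product: 8 2,4-dimethoxybenzene-1,3,5-triol, via aryloxycarbonylketene 4 (not isolated), via acyclic aryl ester 5 (not isolated), via hydroxypyranone 6 (not isolated), via methyl dioxohexanoate 7 (not isolated)
Conditions: Ph2O, 180 °C, sealed tube, Ar; then NaOMe (8 equiv) in MeOH, MeOH distilled off, 150 °C; aq. HCl, 0 °C
Reagents that add atoms: none
Why: Proposed new method: heating expels 2,4,6-trichlorophenol from 3 to give ketene 4, which C-acylates the enol of 2 at one methoxy-bearing α-carbon (the C5–C6 bond in flavone numbering) and so gives aryl ester 5. The second activated acyl group of 5 is taken either directly by the other α-carbon or, more probably, by the enol oxygen (6-exo-trig lactonisation) to give 4-hydroxy-2-pyranone 6; hot methoxide opens 6 to methyl ester 7, whose terminal methoxy-bearing carbon then attacks the ester as its enolate (Claisen condensation, the C8–C8a bond), closing ring A in the 6-(enolendo)-exo-trig mode. Enolisation of the resulting cyclohexane-1,3,5-trione to the triphenoxide of 8 is the irreversible sink, the three carbonyl carbons ending as C–OH and the two methoxymethylene carbons as C–OMe. The closest known reaction types are the cyclocondensation of 1,3-disubstituted acetones with bis(2,4,6-trichlorophenyl) malonates to 4-hydroxy-2-pyranones and the base-induced Claisen cyclisation of 3,5-dioxohexanoates or their pyranone forms to phloroglucinols; neither has been shown with a 1,3-dialkoxyacetone. No stereocentre is formed. The step needs C- over O-acylation in the ring-closing bond, which the methoxide equilibration secures because only the carbocycle can aromatise, while the mirror symmetry of 2 removes any regiochemical question and the excess of 2 keeps a second malonate from acylating 6 or 8.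

Step 3
Reactants: 9 1-(3-hydroxy-4-methoxyphenyl)ethan-1-one
Product: 10 1-[3-(benzyloxy)-4-methoxyphenyl]ethan-1-one
Conditions: BnBr (1.1 equiv), K2CO3, DMF, 60 °C
Reagents that add atoms: benzyl bromide, BrCc1ccccc1
Why: Williamson ether synthesis on the only acidic OH; the phenoxide is far more nucleophilic than the ketone enolate under carbonate conditions, so O-benzylation should be clean.

Step 4
Reactants: 10 1-[3-(benzyloxy)-4-methoxyphenyl]ethan-1-one
Product: 11 ethyl 3-[3-(benzyloxy)-4-methoxyphenyl]-3-oxopropanoate
Conditions: NaH (2.5 equiv), (EtO)2CO (5 equiv), toluene, 110 °C; aq. HCl, 0 °C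
Reagents that add atoms: diethyl carbonate, CCOC(=O)OCC
Why: Claisen condensation of the methyl ketone enolate with diethyl carbonate, driven to completion by irreversible deprotonation of the β-keto ester by the second equivalent of NaH; the benzyl and methyl ethers are stable to the base.

Step 5
Reactants: 8 2,4-dimethoxybenzene-1,3,5-triol; 11 ethyl 3-[3-(benzyloxy)-4-methoxyphenyl]-3-oxopropanoate (2 equiv)
Product: 14 2-[3-(benzyloxy)-4-methoxyphenyl]-5,7-dihydroxy-6,8-dimethoxy-4H-chromen-4-one, via aroylketene 12 (not isolated), via aryl diketone 13 (not isolated)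
Conditions: neat melt, 240 °C, Ar, EtOH and H2O distilled off
Reagents that add atoms: none
Why: Mentzer-type thermal condensation of a phloroglucinol with an aroylacetate, the standard one-step entry to 5,7-dihydroxyflavones: 11 loses ethanol to aroylketene 12, which acylates the single free ring carbon of 8 (directly or through a reversible O-acyl stage) to give diketone 13, and cyclodehydration onto either of the two equivalent ortho hydroxyls gives the same 4-pyranone, forming C4–C4a and O1–C2.

Step 6
Reactants: 14 2-[3-(benzyloxy)-4-methoxyphenyl]-5,7-dihydroxy-6,8-dimethoxy-4H-chromen-4-one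
Product: 15 acerosin, 5,7-dihydroxy-2-(3-hydroxy-4-methoxyphenyl)-6,8-dimethoxy-4H-chromen-4-one
Conditions: H2 (1 atm), 10% Pd/C, THF–MeOH, 23 °C
Reagents that add atoms: none
Why: Catalytic hydrogenolysis of a benzyl aryl ether; at one atmosphere and room temperature the conjugated, hydrogen-bonded C2–C3 double bond of the flavone and the aryl methyl ethers should not be touched.

**Compound list**
1 | 1,3-dimethoxypropan-2-ol | COCC(O)COC | starting material
2 | 1,3-dimethoxypropan-2-one | COCC(=O)COC | intermediate
3 | bis(2,4,6-trichlorophenyl) malonate | O=C(CC(=O)Oc1c(Cl)cc(Cl)cc1Cl)Oc1c(Cl)cc(Cl)cc1Cl | starting material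
4 | 2,4,6-trichlorophenyl 3-oxoprop-2-enoate (aryloxycarbonylketene) | O=C=CC(=O)Oc1c(Cl)cc(Cl)cc1Cl | intermediate
5 | 2,4,6-trichlorophenyl 4,6-dimethoxy-3,5-dioxohexanoate | COCC(=O)C(OC)C(=O)CC(=O)Oc1c(Cl)cc(Cl)cc1Cl | intermediate
6 | 4-hydroxy-5-methoxy-6-(methoxymethyl)-2H-pyran-2-one | COCC1=C(OC)C(O)=CC(=O)O1 | intermediate
7 | methyl 4,6-dimethoxy-3,5-dioxohexanoate | COCC(=O)C(OC)C(=O)CC(=O)OC | intermediate
8 | 2,4-dimethoxybenzene-1,3,5-triol | COc1c(O)cc(O)c(OC)c1O | intermediate
9 | 1-(3-hydroxy-4-methoxyphenyl)ethan-1-one | COc1ccc(C(C)=O)cc1O | starting material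
10 | 1-[3-(benzyloxy)-4-methoxyphenyl]ethan-1-one | COc1ccc(C(C)=O)cc1OCc1ccccc1 | intermediate
11 | ethyl 3-[3-(benzyloxy)-4-methoxyphenyl]-3-oxopropanoate | CCOC(=O)CC(=O)c1ccc(OC)c(OCc2ccccc2)c1 | intermediate
12 | 3-[3-(benzyloxy)-4-methoxyphenyl]prop-1-ene-1,3-dione (aroylketene) | O=C=CC(=O)c1ccc(OC)c(OCc2ccccc2)c1 | intermediate
13 | 1-[3-(benzyloxy)-4-methoxyphenyl]-3-(2,4,6-trihydroxy-3,5-dimethoxyphenyl)propane-1,3-dione | COc1ccc(C(=O)CC(=O)c2c(O)c(OC)c(O)c(OC)c2O)cc1OCc1ccccc1 | intermediate
14 | 2-[3-(benzyloxy)-4-methoxyphenyl]-5,7-dihydroxy-6,8-dimethoxy-4H-chromen-4-one | COc1ccc(-c2cc(=O)c3c(O)c(OC)c(O)c(OC)c3o2)cc1OCc1ccccc1 | intermediate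
15 | acerosin, 5,7-dihydroxy-2-(3-hydroxy-4-methoxyphenyl)-6,8-dimethoxy-4H-chromen-4-one | COc1ccc(-c2cc(=O)c3c(O)c(OC)c(O)c(OC)c3o2)cc1O | target

**Count**
Total steps: 6. Longest linear sequence: 4 steps (steps 1, 2, 5, 6; the ring B branch, steps 3, 4, 5, 6, is equally long).

**Steps most likely to fail**

Step 2 (Proposed new method). Three processes could defeat it. The first C-acylation may be slower than self-condensation or thermal loss of the ketone. The pyranone may be acylated a second time by malonate. The basic stage may stall before ring closure because the ester α-carbon and the diketone carbon are deprotonated ahead of the terminal methoxymethylene carbon. The fallback gives up the open-chain construction of ring A and installs the two methoxy groups on a preformed flavone by known chemistry. It sets out from keto ester 11, which is fused with commercial benzene-1,3,5-triol under the conditions of step 5 (the parent Mentzer reaction) to give 2-[3-(benzyloxy)-4-methoxyphenyl]-5,7-dihydroxy-4H-chromen-4-one F1. N-Bromosuccinimide (2 equiv, DMF, 0 °C) should brominate the two activated ring A positions to give 2-[3-(benzyloxy)-4-methoxyphenyl]-6,8-dibromo-5,7-dihydroxy-4H-chromen-4-one F2. Ullmann-type methoxylation with NaOMe and CuBr in DMF–MeOH at 110 °C, the reaction type that converts ortho-bromophenols into ortho-methoxyphenols, should replace both bromides and arrive at 14, where the route is rejoined. Because positions 6 and 8 end up identical, a ring-opening and reclosure of the pyranone under the basic conditions cannot change the product.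

Step 5. The electron-rich triol may oxidise or decompose in the melt before it is acylated, acylation may stop at oxygen instead of moving to the hindered ring carbon, or a Pechmann-type closure may divert material to a 4-arylcoumarin. The fallback builds the diketone at low temperature by anion chemistry and sets out from 8. Friedel–Crafts acetylation with AcOH and BF3·OEt2 at 80 °C should give 1-(2,4,6-trihydroxy-3,5-dimethoxyphenyl)ethan-1-one F3. Its polyanion, formed with LiN(SiMe3)2 (5 equiv) in THF at −78 °C, is C-acylated at the enolate carbon with 3-(benzyloxy)-4-methoxybenzoyl chloride F4, made from the commercial acid with oxalyl chloride and catalytic DMF. This should give diketone 13 without heat, and catalytic TsOH in toluene at 110 °C should close it to 14, where the route is rejoined.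

Step 6. Over-reduction of the C2–C3 double bond to the flavanone, or a stalled hydrogenolysis through poisoning of the catalyst by traces of chlorophenol or halide carried forward, could spoil the last step. The fallback does without the benzyl group and sets out from 9. Claisen condensation of 9 with diethyl carbonate and NaH (3.5 equiv, one extra for the phenol) in toluene at 110 °C should give ethyl 3-(3-hydroxy-4-methoxyphenyl)-3-oxopropanoate F5. Fusion of F5 with 8 as in step 5 should give 15 directly; acylation of the ring B hydroxyl by the aroylketene is reversible at that temperature, whereas C-acylation followed by cyclodehydration is not.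

**Further compounds**
F1 | step 2 | 2-[3-(benzyloxy)-4-methoxyphenyl]-5,7-dihydroxy-4H-chromen-4-one | COc1ccc(-c2cc(=O)c3c(O)cc(O)cc3o2)cc1OCc1ccccc1
F2 | step 2 | 2-[3-(benzyloxy)-4-methoxyphenyl]-6,8-dibromo-5,7-dihydroxy-4H-chromen-4-one | COc1ccc(-c2cc(=O)c3c(O)c(Br)c(O)c(Br)c3o2)cc1OCc1ccccc1
F3 | step 5 | 1-(2,4,6-trihydroxy-3,5-dimethoxyphenyl)ethan-1-one | CC(=O)c1c(O)c(OC)c(O)c(OC)c1O
F4 | step 5 | 3-(benzyloxy)-4-methoxybenzoyl chloride | COc1ccc(C(Cl)=O)cc1OCc1ccccc1
F5 | step 6 | ethyl 3-(3-hydroxy-4-methoxyphenyl)-3-oxopropanoate | CCOC(=O)CC(=O)c1ccc(OC)c(O)c1
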